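**Retrosynthetic overview**
- The route rests on N4 of the imidazo[1,2-a]pyrazin-3(7H)-one: it is bonded to C3, C8a and C5, so one primary amine nitrogen that already carries C5 and C6 (a phenacylamine) can replace the ring oxygen of an oxazol-5(4H)-one that holds C3, C2, N1, C8a and the arylmethylene carbon on C2.
- Last ring (pyrazine): N7–C6 condensation after Boc removal, then redox-neutral proton shifts (C8–H to the exocyclic carbon, C5–H to N7); the aldehyde-derived arylidene supplies the unsaturation.
- Key disconnection (imidazolone ring): C3–N4 and N4–C8a, from a Z-Erlenmeyer azlactone and 2-amino-4'-hydroxyacetophenone.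
- Azlactone: Boc-Phe-Gly-OH and 4-hydroxybenzaldehyde (Erlenmeyer–Plöchl).
- Ring order: oxazolone (transient carrier), imidazolone, dihydropyrazine.

Key step: step 3

Assumption: coelenterazine has no stereogenic element, so the single-enantiomer requirement imposes nothing; the L-Phe centre (future C8) and the Z-alkene are drawn as expected but both are erased in step 5, and any epimerisation on the way is harmless.

**Step 1**
Reactants: 1 N-Boc-L-phenylalanine N-hydroxysuccinimide ester; 2 glycine
Product: 3 N-Boc-L-phenylalanylglycine (Boc-Phe-Gly-OH)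
Conditions: NaHCO3, THF/H2O, rt; then 1 M HCl to pH 3, 0 °C
Reagents that add atoms: none
Why: Aminolysis of an N-hydroxysuccinimide active ester by glycinate under aqueous bicarbonate is a standard active-ester peptide coupling that needs no carboxyl protection on glycine.

**Step 2**
Reactants: 3 Boc-Phe-Gly-OH; 4 4-hydroxybenzaldehyde
Product: 7 (Z)-4-(4-acetoxybenzylidene)-2-[(1S)-1-(Boc-amino)-2-phenylethyl]oxazol-5(4H)-one, via 4-acetoxybenzaldehyde 5 (not isolated), via 4-unsubstituted oxazolone 6 (not isolated)
Conditions: Ac2O, NaOAc, 75 °C; then cold EtOH/H2O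
Reagents that add atoms: acetic anhydride, CC(=O)OC(C)=O
Why: Erlenmeyer–Plöchl azlactone synthesis, in which the anhydride acetylates the phenol and cyclodehydrates the acylglycine to the oxazolone, whose C4 methylene condenses with the aldehyde to the thermodynamically preferred Z-arylidene while the Boc carbamate should tolerate the acetate-buffered medium.

**Step 3**
Reactants: 7 Z-azlactone; 8 2-amino-1-(4-hydroxyphenyl)ethanone hydrochloride
Product: 11 (Z)-2-[(1S)-1-(Boc-amino)-2-phenylethyl]-4-(4-hydroxybenzylidene)-1-[2-(4-hydroxyphenyl)-2-oxoethyl]-1H-imidazol-5(4H)-one, via ring-opened dehydropeptide amide 9 (not isolated), via O-silylated imidazolone acetate 10 (not isolated)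
Conditions: N-methylmorpholine (slow addition), DMF, 0 °C → rt, Ar; then BSA, 80 °C; then MeOH, K2CO3 (cat.), rt
Reagents that add atoms: none
Why: The amine, released gradually from 8, adds to the lactone carbonyl of 7 (future C3) and opens the ring to amide 9; BSA then silylates the phenol and amide groups, the phenacyl amide nitrogen (N4) adds to the Boc-Phe carbonyl carbon (C8a) and the silylated tetrahedral intermediate expels silanolate, so that water leaves as hexamethyldisiloxane and both C3–N4 and N4–C8a are formed. The closest known reaction type is the conversion of Erlenmeyer azlactones into 4-arylidene-imidazol-5(4H)-ones by amine ring opening and silylative or base-mediated cyclodehydration, the standard entry to GFP-type chromophores. The imidazolone ring closes 5-exo-trig, no stereocentre is created, and the Z-alkene is kept as the thermodynamic isomer. The step needs acylation at the lactone carbonyl in preference to conjugate addition at the arylidene, aminolysis of the aryl acetate and self-condensation of the α-amino ketone; the high acyl-transfer reactivity of the unsaturated azlactone, the low standing concentration of free amine at 0 °C and equimolar stoichiometry should secure this. In the closure, attack of N4 on C8a is the only path to a five-membered ring, and BSA is chosen over HMDS because it brings no ammonia that could condense with the ketone. Methanolic carbonate finally removes the aryl silyl ether and the aryl acetate by transesterification and leaves Boc and the ketone untouched.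

**Step 4**
Reactants: 11 Boc-protected bis-phenol imidazolone
Product: 12 (Z)-2-[(1S)-1-amino-2-phenylethyl]-4-(4-hydroxybenzylidene)-1-[2-(4-hydroxyphenyl)-2-oxoethyl]-1H-imidazol-5(4H)-one hydrochloride
Conditions: 4 M HCl in dioxane, 0 °C → rt, Ar; evaporate, use crude
Reagents that add atoms: hydrogen chloride, Cl
Why: Acidolysis of the tert-butyl carbamate (loss of isobutene and CO2) under anhydrous HCl should leave the arylidene-imidazolone, ketone and phenols intact and deliver the amine as its salt, protected from premature intermolecular reaction.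

**Step 5**
Reactants: 12 amine hydrochloride
Product: 14 coelenterazine, via dihydro arylidene bicycle 13 (not isolated)
Conditions: NaOAc (1.1 equiv), AcOH, degassed EtOH, 70 °C, Ar
Reagents that add atoms: none
Why: Proposed new method: the liberated amine N7 adds to the aryl ketone C6 (6-exo-trig) and dehydrates to the cyclic ketimine 13, in which C8–H lies between the amidine C8a=N1 and the imine nitrogen; acetate-mediated removal of this proton and reprotonation at the arylidene carbon through the C8a=N1–C2=CH azadiene (formal 1,5-prototropy), followed by an imine–enamine shift of C5–H to N7, should give the imidazopyrazinone, driven by formation of the 10π imidazo[1,2-a]pyrazin-3-ol/3(7H)-one system; 13 and 14 are isomers, so no redox reagent is needed; the closest known reaction types are the cyclocondensation of N-deprotected N-phenacyl α-amino amides to dihydropyrazinones that then tautomerise, and the aromatisation-driven isomerisation of exocyclic arylidene dihydroazines to benzylazines.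

**Compound list**
1 | N-Boc-L-phenylalanine N-hydroxysuccinimide ester | CC(C)(C)OC(=O)N[C@@H](Cc1ccccc1)C(=O)ON1C(=O)CCC1=O | starting material
2 | glycine | NCC(=O)O | starting material
3 | N-Boc-L-phenylalanylglycine | CC(C)(C)OC(=O)N[C@@H](Cc1ccccc1)C(=O)NCC(=O)O | intermediate
4 | 4-hydroxybenzaldehyde | O=Cc1ccc(O)cc1 | starting material
5 | 4-acetoxybenzaldehyde | CC(=O)Oc1ccc(C=O)cc1 | intermediate (not isolated)
6 | 2-[(1S)-1-(Boc-amino)-2-phenylethyl]oxazol-5(4H)-one | CC(C)(C)OC(=O)N[C@@H](Cc1ccccc1)C1=NCC(=O)O1 | intermediate (not isolated)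
7 | (Z)-4-(4-acetoxybenzylidene)-2-[(1S)-1-(Boc-amino)-2-phenylethyl]oxazol-5(4H)-one | CC(C)(C)OC(=O)N[C@@H](Cc1ccccc1)C1=N/C(=C\c2ccc(OC(C)=O)cc2)C(=O)O1 | intermediate
8 | 2-amino-1-(4-hydroxyphenyl)ethanone hydrochloride | Cl.NCC(=O)c1ccc(O)cc1 | starting material
9 | (Z)-N-(Boc-L-phenylalanyl)-O-acetyl-α,β-dehydrotyrosine N-[2-(4-hydroxyphenyl)-2-oxoethyl]amide | CC(C)(C)OC(=O)N[C@@H](Cc1ccccc1)C(=O)N/C(=C\c1ccc(OC(C)=O)cc1)C(=O)NCC(=O)c1ccc(O)cc1 | intermediate (not isolated)
10 | (Z)-4-(4-acetoxybenzylidene)-2-[(1S)-1-(Boc-amino)-2-phenylethyl]-1-[2-oxo-2-(4-trimethylsilyloxyphenyl)ethyl]-1H-imidazol-5(4H)-one | CC(C)(C)OC(=O)N[C@@H](Cc1ccccc1)C1=N/C(=C\c2ccc(OC(C)=O)cc2)C(=O)N1CC(=O)c1ccc(O[Si](C)(C)C)cc1 | intermediate (not isolated)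
11 | (Z)-2-[(1S)-1-(Boc-amino)-2-phenylethyl]-4-(4-hydroxybenzylidene)-1-[2-(4-hydroxyphenyl)-2-oxoethyl]-1H-imidazol-5(4H)-one | CC(C)(C)OC(=O)N[C@@H](Cc1ccccc1)C1=N/C(=C\c2ccc(O)cc2)C(=O)N1CC(=O)c1ccc(O)cc1 | intermediate
12 | (Z)-2-[(1S)-1-amino-2-phenylethyl]-4-(4-hydroxybenzylidene)-1-[2-(4-hydroxyphenyl)-2-oxoethyl]-1H-imidazol-5(4H)-one hydrochloride | Cl.N[C@@H](Cc1ccccc1)C1=N/C(=C\c2ccc(O)cc2)C(=O)N1CC(=O)c1ccc(O)cc1 | intermediate
13 | (8S,Z)-8-benzyl-2-(4-hydroxybenzylidene)-6-(4-hydroxyphenyl)-5,8-dihydroimidazo[1,2-a]pyrazin-3(2H)-one | O=C1N2CC(c3ccc(O)cc3)=N[C@@H](Cc3ccccc3)C2=N/C1=C\c1ccc(O)cc1 | intermediate (not isolated)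
14 | coelenterazine, 8-benzyl-2-(4-hydroxybenzyl)-6-(4-hydroxyphenyl)imidazo[1,2-a]pyrazin-3(7H)-one | O=c1c(Cc2ccc(O)cc2)nc2c(Cc3ccccc3)[nH]c(-c3ccc(O)cc3)cn1-2 | target

**Total step count:** 5. **Longest linear sequence:** 5 steps (1 → 3 → 7 → 11 → 12 → 14).

**Steps most likely to fail**

Step 5. The proton relay from C8 to the arylidene carbon may not take place after ring closure, or the dihydropyrazine may be dehydrogenated by adventitious oxygen. The fallback sets out from 13 and uses a known redox pair instead of the isomerisation. Compound 13 is dehydrogenated on purpose with activated MnO2 (CH2Cl2/MeOH, rt) to dehydrocoelenterazine F1. F1 is then reduced with NaBH4 (MeOH/CH2Cl2, 0 °C, Ar), hydride adding to the arylidene carbon, which is the established reduction of this compound. The route is rejoined at 14.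

Step 3. The freed α-amino ketone may self-condense to a dihydropyrazine before it is acylated, the ketone may interfere during cyclodehydration, or closure may be incomplete with the branched acyl group. The fallback sets out from 7 and masks the ketone as a carbinol. Racemic 2-amino-1-(4-hydroxyphenyl)ethanol hydrochloride (octopamine hydrochloride, commercial) with Et3N in MeOH at rt opens 7 to the hydroxy amide F2. K2CO3 in MeOH at 60 °C closes the ring and methanolyses the acetate to the carbinol imidazolone F3. DDQ in dioxane at rt, a known oxidation of 4-hydroxybenzylic alcohols, then gives the aryl ketone. The route is rejoined at 11.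

Step 2. The Boc group may be lost or the oxazolone may self-condense in hot anhydride, and aliphatic acylglycines often convert poorly. The fallback sets out from 1 and builds the dehydroamino acid by Horner–Wadsworth–Emmons olefination:
- Commercial methyl 2-(benzyloxycarbonylamino)-2-(dimethoxyphosphoryl)acetate is hydrogenolysed (H2, Pd/C, MeOH) to methyl 2-amino-2-(dimethoxyphosphoryl)acetate F4.
- F4 is acylated with 1 (N-methylmorpholine, CH2Cl2) to the phosphonodipeptide F5.
- F5 is olefinated with purchased 5 and DBU (CH2Cl2, −20 °C → rt) to the Z-dehydrodipeptide ester F6.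
- LiOH (THF/H2O) cleaves the methyl ester and the aryl acetate to the acid F7.
- Ac2O/NaOAc at rt cyclodehydrates F7 and re-acetylates the phenol.

The route is rejoined at 7.

**Further compounds**
F1 | step 5 | dehydrocoelenterazine, (Z)-8-benzyl-2-(4-hydroxybenzylidene)-6-(4-hydroxyphenyl)imidazo[1,2-a]pyrazin-3(2H)-one | O=C1N2C=C(c3ccc(O)cc3)N=C(Cc3ccccc3)C2=N/C1=C\c1ccc(O)cc1
F2 | step 3 | (Z)-N-(Boc-L-phenylalanyl)-O-acetyl-α,β-dehydrotyrosine N-[2-hydroxy-2-(4-hydroxyphenyl)ethyl]amide (carbinol epimers) | CC(C)(C)OC(=O)N[C@@H](Cc1ccccc1)C(=O)N/C(=C\c1ccc(OC(C)=O)cc1)C(=O)NCC(O)c1ccc(O)cc1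
F3 | step 3 | (Z)-2-[(1S)-1-(Boc-amino)-2-phenylethyl]-4-(4-hydroxybenzylidene)-1-[2-hydroxy-2-(4-hydroxyphenyl)ethyl]-1H-imidazol-5(4H)-one (carbinol epimers) | CC(C)(C)OC(=O)N[C@@H](Cc1ccccc1)C1=N/C(=C\c2ccc(O)cc2)C(=O)N1CC(O)c1ccc(O)cc1
F4 | step 2 | methyl 2-amino-2-(dimethoxyphosphoryl)acetate (racemic) | COC(=O)C(N)P(=O)(OC)OC
F5 | step 2 | methyl 2-(Boc-L-phenylalanylamino)-2-(dimethoxyphosphoryl)acetate (epimers at the phosphonate carbon) | CC(C)(C)OC(=O)N[C@@H](Cc1ccccc1)C(=O)NC(C(=O)OC)P(=O)(OC)OC
F6 | step 2 | methyl (Z)-N-(Boc-L-phenylalanyl)-O-acetyl-α,β-dehydrotyrosinate | CC(C)(C)OC(=O)N[C@@H](Cc1ccccc1)C(=O)N/C(=C\c1ccc(OC(C)=O)cc1)C(=O)OC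
F7 | step 2 | (Z)-N-(Boc-L-phenylalanyl)-α,β-dehydrotyrosine | CC(C)(C)OC(=O)N[C@@H](Cc1ccccc1)C(=O)N/C(=C\c1ccc(O)cc1)C(=O)O
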